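The pyran ring C is cut at C4–C4a and O1–C2, which gives a ring-A resorcinol and a ring-B cinnamaldehyde. The key step exploits the local C2v symmetry of ring A. In 2-prenyl-5-silyloxyresorcinol the oxygens that become O1 and O7 flank the prenylated C8, and the carbons that become C4a and C6 are equivalent. The capped O5 cannot cyclise, so only the 8-prenyl isomer can arise. A single chiral-acid-catalysed dehydrative [3+3] annulation makes both bonds, closes the pyran and sets C2. Immediate reduction of C3=C4, methylation of O7 and buffered fluoride deprotection complete the route.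

Key step: step 5

Assumption: the sense of induction of the chiral acid cannot be predicted with confidence. The catalyst enantiomer taken is the one that screening shows to lead to (2S).

Design notes:
- **O5 protecting group.** O5 carries TIPS. Its bulk should sharpen the discrimination in step 2 and resist acid and released water in step 5. After ring closure it is pushed towards C6 and shields that position.
- **Ring-B protecting groups.** The ring-B phenols carry TBS, so one fluoride treatment frees all three oxygens.
- **Order of the endgame.** The flavene is the only configurationally fragile compound, so it is reduced before anything else is done to it.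
- **Methylation method.** The methyl ether is installed under neutral Mitsunobu conditions, because carbonate bases can scramble aryl silyl ethers.

Step 1
Reactants: 1 phloroglucinol; 2 prenyl bromide
Product: 3 2-prenylphloroglucinol
Conditions: 1 (2 equiv), KOH (1 equiv per 2), H2O, 0 °C to rt, Ar; cold work-up at pH 5–6
Reagents that add atoms: none
Why: C-alkylation of the ambident phloroglucinolate is favoured in water because hydrogen bonding blocks the oxygens; the three ring C–H positions are equivalent, and the excess of cheap, water-soluble 1 limits polyprenylation.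

Step 2
Reactants: 3 2-prenylphloroglucinol
Product: 4 2-prenyl-5-(triisopropylsilyloxy)benzene-1,3-diol
Conditions: TIPSCl (1.0 equiv, slow addition), imidazole, CH2Cl2–DMF, −20 to 0 °C
Reagents that add atoms: triisopropylsilyl chloride, CC(C)[Si](Cl)(C(C)C)C(C)C
Why: Imidazole-promoted phenol silylation is sterically governed, so the hydroxyl para to the prenyl group (two ortho hydrogens) should react ahead of the two hydroxyls that abut the prenyl CH2, and the bulky silyl chloride widens that gap.

Step 3
Reactants: 5 2,4-dihydroxybenzaldehyde
Product: 6 2,4-bis(tert-butyldimethylsilyloxy)benzaldehyde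
Conditions: TBSCl (2.4 equiv), imidazole, DMF, rt
Reagents that add atoms: tert-butyldimethylsilyl chloride, CC(C)(C)[Si](C)(C)Cl
Why: Exhaustive phenol silylation in DMF overcomes the hydrogen bond of the 2-hydroxyl to the aldehyde, and masking both ring-B oxygens stops them from acting as nucleophiles in step 5.

Step 4
Reactants: 6 2,4-bis(tert-butyldimethylsilyloxy)benzaldehyde
Product: 7 (E)-3-[2,4-bis(tert-butyldimethylsilyloxy)phenyl]prop-2-enal
Conditions: Ph3P=CHCHO (1.15 equiv), toluene, 85 °C
Reagents that add atoms: (triphenylphosphoranylidene)acetaldehyde, O=CC=P(c1ccccc1)(c1ccccc1)c1ccccc1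
Why: The Wittig reaction of a stabilised formyl ylide gives the (E)-enal under neutral conditions that leave aryl silyl ethers intact, and the small excess of ylide limits a second homologation.

Step 5
Reactants: 4 2-prenyl-5-(triisopropylsilyloxy)benzene-1,3-diol; 7 (E)-3-[2,4-bis(tert-butyldimethylsilyloxy)phenyl]prop-2-enal
Product: 10 (2S)-7-hydroxy-8-prenyl-5-(triisopropylsilyloxy)-2',4'-bis(tert-butyldimethylsilyloxy)flav-3-ene, via allylic carbinol 8 (not isolated), via vinylogous o-quinone methide 9 (not isolated)
Conditions: 3,3'-bis(2,4,6-triisopropylphenyl)-1,1'-binaphthyl-2,2'-diyl N-triflylphosphoramide (5–10 mol %, enantiomer chosen for (2S)-10), 4 (1.5 equiv), slow addition of 7, 5 Å MS, toluene (0.02 M), −60 to −40 °C, dark; Et3N quench at −40 °C, filtration through Et3N-deactivated silica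
Reagents that add atoms: none
Why: Proposed new method: the acid-bound enal 7, the most basic site in the flask, is attacked at its carbonyl carbon by one of the two equivalent C–H carbons of 4 (Friedel–Crafts hydroxyalkylation, forms C4–C4a) to give carbinol 8, which loses water to the vinylogous o-quinone methide 9, present largely as its O-protonated allyl cation paired with the chiral phosphoramide anion. The closest known reaction types are the racemic amine- or boronic-acid-mediated chromene annulation of phenols with enals and the chiral N-triflylphosphoramide-catalysed intramolecular allylic substitution of o-hydroxyaryl allylic alcohols to 2-aryl-2H-chromenes; what is new is running the C–C bond formation and the enantioselective closure under one chiral acid. The pyran ring closes by O1–C2 bond formation, either as an oxa-6π electrocyclisation of (Z)-configured 9 or as 6-endo collapse of the contact ion pair. C2 is the only new stereocentre and its face is chosen by the counter-anion, hydrogen-bonded to the C8a hydroxyl and screening one face of the planar C2–C3–C4 unit; since the two flavene enantiomers are equal in energy the selection must be kinetic, hence the apolar solvent, low temperature, low loading and cold amine quench that suppress re-ionisation of the doubly activated C2–O1 bond. Site selectivity needs no control because both C–H carbons and both free hydroxyls of 4 are symmetry-related and the silylated O5 cannot close, while carbonyl rather than β-carbon attack is favoured by bifunctional binding (P=O to the ortho phenol, N–H to the aldehyde) and by retention of the donor-styrene conjugation. The prenyl alkene should be spared because the enal levels the acidity at low temperature, and a second annulation at C6 or capture of the cation by another arene is held back by excess 4, slow addition of 7, dilution and the bulk of the O5 silyl group.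

Step 6
Reactants: 10 (2S)-7-hydroxy-8-prenyl-5-(triisopropylsilyloxy)-2',4'-bis(tert-butyldimethylsilyloxy)flav-3-ene
Product: 11 (2S)-7-hydroxy-8-prenyl-5-(triisopropylsilyloxy)-2',4'-bis(tert-butyldimethylsilyloxy)flavan
Conditions: 2-nitrobenzenesulfonylhydrazide (portionwise), Et3N, CH2Cl2, rt, dark, stopped at full consumption of 10
Reagents that add atoms: none
Why: Diimide reduction transfers H2 in a concerted syn fashion at a rate set mainly by alkene substitution, so the cis-disubstituted conjugated C3=C4 bond should react well before the trisubstituted prenyl alkene; without acid, metal or heat C2 is untouched, and it becomes locked because the flavan can neither ring-open electrocyclically nor ionise allylically.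

Step 7
Reactants: 11 (2S)-7-hydroxy-8-prenyl-5-(triisopropylsilyloxy)-2',4'-bis(tert-butyldimethylsilyloxy)flavan
Product: 12 (2S)-7-methoxy-8-prenyl-5-(triisopropylsilyloxy)-2',4'-bis(tert-butyldimethylsilyloxy)flavan
Conditions: MeOH, PPh3, DIAD, THF, 0 °C to rt
Reagents that add atoms: methanol, CO
Why: Mitsunobu etherification methylates the only free phenol under essentially neutral conditions, which avoids the phenoxide-mediated silyl transfer that accompanies carbonate/alkyl halide methods.

Step 8
Reactants: 12 (2S)-7-methoxy-8-prenyl-5-(triisopropylsilyloxy)-2',4'-bis(tert-butyldimethylsilyloxy)flavan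
Product: 13 (2S)-5,2',4'-trihydroxy-7-methoxy-8-prenylflavan (target)
Conditions: TBAF/AcOH (1:1, 3.6 equiv), THF, 0 °C, Ar; pH 6 buffer work-up
Reagents that add atoms: none
Why: Fluoride-induced desilylation of aryl silyl ethers is fast at 0 °C, and the acetic acid buffer keeps the liberated phenols protonated, so neither air oxidation nor opening of a 4'-phenoxide to a p-quinone methide (which would racemise C2) can set in.

Compound list
1 | phloroglucinol (benzene-1,3,5-triol) | Oc1cc(O)cc(O)c1 | starting material
2 | prenyl bromide (1-bromo-3-methylbut-2-ene) | CC(C)=CCBr | starting material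
3 | 2-prenylphloroglucinol, 2-(3-methylbut-2-en-1-yl)benzene-1,3,5-triol | CC(C)=CCc1c(O)cc(O)cc1O | intermediate
4 | 2-prenyl-5-(triisopropylsilyloxy)benzene-1,3-diol | CC(C)=CCc1c(O)cc(O[Si](C(C)C)(C(C)C)C(C)C)cc1O | intermediate
5 | 2,4-dihydroxybenzaldehyde | O=Cc1ccc(O)cc1O | starting material
6 | 2,4-bis(tert-butyldimethylsilyloxy)benzaldehyde | O=Cc1ccc(O[Si](C)(C)C(C)(C)C)cc1O[Si](C)(C)C(C)(C)C | intermediate
7 | (E)-3-[2,4-bis(tert-butyldimethylsilyloxy)phenyl]prop-2-enal | O=C/C=C/c1ccc(O[Si](C)(C)C(C)(C)C)cc1O[Si](C)(C)C(C)(C)C | intermediate
8 | 4-{(E)-3-[2,4-bis(tert-butyldimethylsilyloxy)phenyl]-1-hydroxyprop-2-enyl}-2-prenyl-5-(triisopropylsilyloxy)benzene-1,3-diol (carbinol configuration undefined, erased on dehydration) | OC(/C=C/c1ccc(O[Si](C)(C)C(C)(C)C)cc1O[Si](C)(C)C(C)(C)C)c1c(O)c(CC=C(C)C)c(O)cc1O[Si](C(C)C)(C(C)C)C(C)C | intermediate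
9 | (6Z)-6-{(E)-3-[2,4-bis(tert-butyldimethylsilyloxy)phenyl]prop-2-enylidene}-3-hydroxy-2-prenyl-5-(triisopropylsilyloxy)cyclohexa-2,4-dien-1-one | O=C1C(CC=C(C)C)=C(O)C=C(O[Si](C(C)C)(C(C)C)C(C)C)/C1=C/C=C/c1ccc(O[Si](C)(C)C(C)(C)C)cc1O[Si](C)(C)C(C)(C)C | intermediate
10 | (2S)-7-hydroxy-8-prenyl-5-(triisopropylsilyloxy)-2',4'-bis(tert-butyldimethylsilyloxy)flav-3-ene | Oc1cc(O[Si](C(C)C)(C(C)C)C(C)C)c2c(c1CC=C(C)C)O[C@H](c1ccc(O[Si](C)(C)C(C)(C)C)cc1O[Si](C)(C)C(C)(C)C)C=C2 | intermediate
11 | (2S)-7-hydroxy-8-prenyl-5-(triisopropylsilyloxy)-2',4'-bis(tert-butyldimethylsilyloxy)flavan | Oc1cc(O[Si](C(C)C)(C(C)C)C(C)C)c2c(c1CC=C(C)C)O[C@H](c1ccc(O[Si](C)(C)C(C)(C)C)cc1O[Si](C)(C)C(C)(C)C)CC2 | intermediate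
12 | (2S)-7-methoxy-8-prenyl-5-(triisopropylsilyloxy)-2',4'-bis(tert-butyldimethylsilyloxy)flavan | COc1cc(O[Si](C(C)C)(C(C)C)C(C)C)c2c(c1CC=C(C)C)O[C@H](c1ccc(O[Si](C)(C)C(C)(C)C)cc1O[Si](C)(C)C(C)(C)C)CC2 | intermediate
13 | 4-[(2S)-5-hydroxy-7-methoxy-8-(3-methylbut-2-enyl)-3,4-dihydro-2H-chromen-2-yl]benzene-1,3-diol | COc1cc(O)c2c(c1CC=C(C)C)O[C@H](c1ccc(O)cc1O)CC2 | target

Total step count: 8. Longest linear sequence: 6 steps (1, 2, 5, 6, 7, 8). The ring-B branch 3, 4, 5, 6, 7, 8 is equally long.

Steps most likely to fail

**Step 5.** Several things may go wrong: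
- The arene may attack the β-carbon instead of the carbonyl carbon.
- The new allylic aryl ether may re-ionise under the acid, with erosion of enantiopurity.
- A flanking hydroxyl may add to the prenyl alkene.
- A second annulation may occur at C6.
- A further arene may capture the cation.
- The flavene may disproportionate by hydride transfer.

The fallback uses known chemistry and obtains the configuration by separation instead of catalysis. It sets out from 4 and 7. The established amine-salt-mediated chromene annulation (ethylenediammonium diacetate cat., toluene, 90 °C; condensation, o-quinone methide, oxa-6π closure) should give the racemic flav-3-ene F1. Diimide reduction as in step 6 converts it into the configurationally stable racemic flavan F2. This is resolved by preparative chromatography on a polysaccharide chiral stationary phase. The (2S)-enantiomer is 11, where the route is rejoined, and the (2R)-flavan F3 is set aside.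

**Step 6.** The prenyl alkene may be saturated once an excess of diimide becomes necessary. The reaction may also stall, because diimide can disproportionate faster than it reaches the flanked C3=C4 bond. The fallback sets out from 10 and uses homogeneous hydrogenation with RhCl(PPh3)3 (cat.), H2 (1 atm), toluene, rt. Selection then rests on access of the alkene to a crowded metal centre, which discriminates strongly against trisubstituted alkenes. It returns to the route at 11 and makes no new compound.

**Step 2.** Discrimination among the three phenols may be insufficient and bis-silylation may occur, which would burden the separation. In the fallback the substitution pattern is fixed by directed ortho-metalation instead of by sterics. It sets out from 1 and replaces steps 1 and 2.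
- TIPSCl (0.5 equiv), imidazole, DMF on excess 1, whose hydroxyls are all equivalent, gives 5-(triisopropylsilyloxy)benzene-1,3-diol F4.
- MOMCl, iPr2NEt, CH2Cl2 gives the bis-MOM ether F5.
- n-BuLi, THF, 0 °C lithiates between the two OMOM groups. CuBr·SMe2 (cat.) and 2 then give the prenylated bis-MOM ether F6.
- Catalytic HCl in MeOH at 40 °C cleaves the acetals while the aryl TIPS ether survives, and the route is rejoined at 4.

Further compounds
F1 | step 5 | racemic 7-hydroxy-8-prenyl-5-(triisopropylsilyloxy)-2',4'-bis(tert-butyldimethylsilyloxy)flav-3-ene | Oc1cc(O[Si](C(C)C)(C(C)C)C(C)C)c2c(c1CC=C(C)C)OC(c1ccc(O[Si](C)(C)C(C)(C)C)cc1O[Si](C)(C)C(C)(C)C)C=C2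
F2 | step 5 | racemic 7-hydroxy-8-prenyl-5-(triisopropylsilyloxy)-2',4'-bis(tert-butyldimethylsilyloxy)flavan | Oc1cc(O[Si](C(C)C)(C(C)C)C(C)C)c2c(c1CC=C(C)C)OC(c1ccc(O[Si](C)(C)C(C)(C)C)cc1O[Si](C)(C)C(C)(C)C)CC2
F3 | step 5 | (2R)-7-hydroxy-8-prenyl-5-(triisopropylsilyloxy)-2',4'-bis(tert-butyldimethylsilyloxy)flavan | Oc1cc(O[Si](C(C)C)(C(C)C)C(C)C)c2c(c1CC=C(C)C)O[C@@H](c1ccc(O[Si](C)(C)C(C)(C)C)cc1O[Si](C)(C)C(C)(C)C)CC2
F0 | step 6 | none | none
F4 | step 2 | 5-(triisopropylsilyloxy)benzene-1,3-diol | Oc1cc(O)cc(O[Si](C(C)C)(C(C)C)C(C)C)c1
F5 | step 2 | [3,5-bis(methoxymethoxy)phenoxy]triisopropylsilane | COCOc1cc(OCOC)cc(O[Si](C(C)C)(C(C)C)C(C)C)c1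
F6 | step 2 | [3,5-bis(methoxymethoxy)-4-(3-methylbut-2-enyl)phenoxy]triisopropylsilane | COCOc1cc(O[Si](C(C)C)(C(C)C)C(C)C)cc(OCOC)c1CC=C(C)C
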